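**Plan**
- Retrosynthesis: the O1–C2 bond of the dihydropyran ring is cut first, giving 2-methyl-6-phytylhydroquinone. Next the aryl–CH2 bond (C4a–C4) is cut to a brominated hydroquinone dimethyl ether and phytyl bromide. The para oxygen is traced back to 2-bromo-6-methylphenol.
- Forward: para-oxidation and reductive methylation of the bromophenol, copper-mediated attachment of the intact C20 chain, oxidative unmasking to the quinone, reduction, and closure of the only new ring as the last step.
- Enabling feature: C2 of the dihydropyran ring is a tertiary ether carbon (CH3 and the C16 chain) bonded to O1. It maps onto C3′ of a phytyl E-alkene placed ortho to a phenolic hydroxyl that can add across it.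
- Stereochemistry: 4′R and 8′R come unchanged from natural (7R,11R)-phytol; 2R is set in the ring closure by tocopherol cyclase acting on the E-alkene.

Key step: step 7

Assumption: an active preparation of recombinant tocopherol cyclase (Arabidopsis thaliana VTE1 without transit peptide, expressed in Escherichia coli) is taken to be at hand, and commercial natural phytol is taken to be the (2E,7R,11R) isomer. "Phytyl" stands throughout for (2E,7R,11R)-3,7,11,15-tetramethylhexadec-2-en-1-yl.

**Step 1**
Reactants: 1 2-bromo-6-methylphenol
Product: 2 2-bromo-6-methyl-1,4-benzoquinone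
Conditions: (KSO3)2NO (2.2 equiv), KH2PO4 buffer, acetone/H2O, 0 °C to rt
Reagents that add atoms: dipotassium nitrosodisulfonate (Fremy's salt), [K+].[K+].[O]N(S(=O)(=O)[O-])S(=O)(=O)[O-]
Why: Teuber oxidation, in which one nitroxyl radical removes the phenolic hydrogen, a second adds through oxygen at the free para carbon of the phenoxyl radical and loss of imidodisulfonate gives the para-quinone, the ortho positions being blocked by bromine and methyl.

**Step 2**
Reactants: 2 2-bromo-6-methyl-1,4-benzoquinone
Product: 4 1-bromo-2,5-dimethoxy-3-methylbenzene, via bromohydroquinone 3 (not isolated)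
Conditions: Na2S2O4, n-Bu4NBr (cat.), THF/H2O, rt, N2; then aq. KOH, Me2SO4, rt
Reagents that add atoms: dimethyl sulfate, COS(=O)(=O)OC
Why: Reductive methylation of a quinone, in which dithionite gives hydroquinone 3 and both phenoxide oxygens are methylated under phase-transfer Williamson conditions before air can reoxidise them, the aryl bromide being inert to both reagents.

**Step 3**
Reactants: 5 (2E,7R,11R)-phytol
Product: 6 (2E,7R,11R)-phytyl bromide
Conditions: PBr3 (0.4 equiv), pyridine (cat.), Et2O, −10 to 0 °C, dark; used crude at once
Reagents that add atoms: phosphorus tribromide, BrP(Br)Br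
Why: Bromination of a primary allylic alcohol with PBr3, in which bromide displaces the phosphite ester at C1 in an SN2 manner at low temperature, so the E double bond and the remote 7R and 11R centres should be kept.

**Step 4**
Reactants: 4 1-bromo-2,5-dimethoxy-3-methylbenzene; 6 (2E,7R,11R)-phytyl bromide
Product: 9 2,5-dimethoxy-1-methyl-3-[(2E,7R,11R)-phytyl]benzene, via aryllithium 7 (not isolated), via arylcopper 8 (not isolated)
Conditions: 4 (1.3 equiv), n-BuLi, THF, −78 °C; CuBr·SMe2 (1.3 equiv), −78 to −40 °C; then 6, −78 to 0 °C; aq. NH4Cl work-up
Reagents that add atoms: none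
Why: Bromine–lithium exchange and transmetalation give an arylcopper reagent that should alkylate the allylic bromide at its primary CH2 terminus (SN2 and not SN2′, the other terminus being fully substituted) with retention of the E geometry, the standard copper-mediated prenylation of protected hydroquinones, to which methyl ethers are inert.

**Step 5**
Reactants: 9 2,5-dimethoxy-1-methyl-3-[(2E,7R,11R)-phytyl]benzene
Product: 10 2-methyl-6-[(2E,7R,11R)-phytyl]-1,4-benzoquinone
Conditions: (NH4)2Ce(NO3)6 (2.5 equiv), MeCN/CH2Cl2/H2O, 0 °C, dark; chromatography on SiO2 (AgNO3-impregnated if Z isomer must be removed)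
Reagents that add atoms: water, O
Why: Oxidative demethylation of a 1,4-dimethoxyarene by tetravalent cerium, in which two one-electron oxidations and attack of water at the methoxy-bearing carbons release methanol and give the para-quinone, a reaction routinely run on polyprenylated dimethoxyarenes without harm to trisubstituted alkenes and one whose product cannot cyclise to a chromanol of uncontrolled C2 configuration.

**Step 6**
Reactants: 10 2-methyl-6-[(2E,7R,11R)-phytyl]-1,4-benzoquinone
Product: 11 2-methyl-6-[(2E,7R,11R)-phytyl]benzene-1,4-diol
Conditions: aq. Na2S2O4, Et2O, rt, argon, shaken until colourless; dried and concentrated under argon, used at once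
Reagents that add atoms: none
Why: Dithionite reduction of a para-quinone to the hydroquinone is fast and selective in a two-phase system, leaves the alkene untouched and under argon should deliver the air-sensitive cyclase substrate for immediate use.

**Step 7**
Reactants: 11 2-methyl-6-[(2E,7R,11R)-phytyl]benzene-1,4-diol
Product: 12 (2R,4′R,8′R)-δ-tocopherol, (2R)-2,8-dimethyl-2-[(4R,8R)-4,8,12-trimethyltridecyl]-3,4-dihydro-2H-chromen-6-ol
Conditions: recombinant tocopherol cyclase (Arabidopsis thaliana VTE1, expressed in Escherichia coli, cell-free extract), KH2PO4/K2HPO4 buffer pH 7.3, sodium L-ascorbate, dithiothreitol, Tween 80, 11 added in EtOH, argon, dark, 30 °C; hexane extraction under argon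
Reagents that add atoms: none
Why: The cyclase acts as a chiral Brønsted acid: an acidic active-site residue protonates C2′ of the phytyl E-alkene (the future C3), and the tertiary cation developing at C3′ (the future C2) is captured from the opposite face by the oxygen of the 1-hydroxyl, an anti, Markovnikov addition of O–H across the double bond that forms the O1–C2 bond. The closest known reaction type is the acid-catalysed intramolecular hydroalkoxylation of ortho-prenylphenols to 2,2-dialkylchromans, and this enzymatic version is the native ring closure of tocopherol biosynthesis, which recombinant cyclase carries out in vitro on this very quinol. The dihydropyran ring closes in the 6-endo-trig mode. The new stereocentre C2 should be set as R by the enzyme pocket, which binds the folded chain so that proton and oxygen reach fixed, opposite faces of the E-alkene, while 4′R and 8′R are carried over unchanged from phytol. The step needs facial selectivity (enzyme), site selectivity (only the hydroxyl flanked by methyl and phytyl lies ortho to the chain and can reach C3′, the 4-hydroxyl cannot) and a reduced substrate (ascorbate, dithiothreitol and argon keep 11 from oxidising to quinone 10, which is not cyclised). At pH 7.3 and 30 °C no uncatalysed acid cyclisation should compete, so no 2S epimer is expected from a background reaction.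

**Compound list**
1 | 2-bromo-6-methylphenol | Cc1cccc(Br)c1O | starting material
2 | 2-bromo-6-methyl-1,4-benzoquinone (2-bromo-6-methylcyclohexa-2,5-diene-1,4-dione) | CC1=CC(=O)C=C(Br)C1=O | intermediate
3 | 2-bromo-6-methylbenzene-1,4-diol | Cc1cc(O)cc(Br)c1O | intermediate
4 | 1-bromo-2,5-dimethoxy-3-methylbenzene | COc1cc(C)c(OC)c(Br)c1 | intermediate
5 | (2E,7R,11R)-phytol, (2E,7R,11R)-3,7,11,15-tetramethylhexadec-2-en-1-ol | OC/C=C(\C)CCC[C@H](C)CCC[C@H](C)CCCC(C)C | starting material
6 | (2E,7R,11R)-phytyl bromide, (2E,7R,11R)-1-bromo-3,7,11,15-tetramethylhexadec-2-ene | BrC/C=C(\C)CCC[C@H](C)CCC[C@H](C)CCCC(C)C | intermediate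
7 | (2,5-dimethoxy-3-methylphenyl)lithium | [Li]c1cc(OC)cc(C)c1OC | intermediate
8 | (2,5-dimethoxy-3-methylphenyl)copper | [Cu]c1cc(OC)cc(C)c1OC | intermediate
9 | 2,5-dimethoxy-1-methyl-3-[(2E,7R,11R)-3,7,11,15-tetramethylhexadec-2-en-1-yl]benzene | COc1cc(C)c(OC)c(C/C=C(\C)CCC[C@H](C)CCC[C@H](C)CCCC(C)C)c1 | intermediate
10 | 2-methyl-6-[(2E,7R,11R)-3,7,11,15-tetramethylhexadec-2-en-1-yl]cyclohexa-2,5-diene-1,4-dione | CC1=CC(=O)C=C(C/C=C(\C)CCC[C@H](C)CCC[C@H](C)CCCC(C)C)C1=O | intermediate
11 | 2-methyl-6-[(2E,7R,11R)-3,7,11,15-tetramethylhexadec-2-en-1-yl]benzene-1,4-diol | Cc1cc(O)cc(C/C=C(\C)CCC[C@H](C)CCC[C@H](C)CCCC(C)C)c1O | intermediate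
12 | (2R,4′R,8′R)-δ-tocopherol, (2R)-2,8-dimethyl-2-[(4R,8R)-4,8,12-trimethyltridecyl]-3,4-dihydro-2H-chromen-6-ol | Cc1cc(O)cc2c1O[C@](C)(CCC[C@H](C)CCC[C@H](C)CCCC(C)C)CC2 | target

**Totals**
Total step count: 7. Longest linear sequence: 6 steps (steps 1, 2, 4, 5, 6, 7 from 2-bromo-6-methylphenol); step 3 is the one-step side branch.

**Steps most likely to fail**

Step 7. The membrane-associated enzyme may turn over slowly with a very lipophilic substrate delivered from detergent micelles, and 11 may reoxidise to the quinone, which is not accepted. The fallback sets out from 11 and comes back at 12. The same O1–C2 bond is closed without enzyme by Brønsted-acid hydroalkoxylation (p-TsOH·H2O cat., toluene, 80 °C, argon). This should give 12 together with its C2 epimer (2S,4′R,8′R)-δ-tocopherol F1. The two are then separated by preparative HPLC on a cellulose tris(3,5-dimethylphenylcarbamate) phase, the established way to resolve 2-epimeric tocopherols, to give 12.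

Step 4. The arylcopper may attack the tertiary allyl terminus, the E geometry may leak through allylic isomerisation of the bromide, or transfer from the hindered, doubly ortho-substituted aryl group may be slow and leave phytyl homocoupling to win. The fallback sets out from 6 and comes back at 10, bypassing steps 4 and 5. Commercial 2-methylphenol (Cc1ccccc1O) is deprotonated with NaH in toluene to sodium 2-methylphenoxide F2. As a tight ion pair in the non-polar solvent it should be C-alkylated by 6 at its free ortho position to give 2-methyl-6-[(2E,7R,11R)-phytyl]phenol F3, which is separated from aryl ether and para isomer by chromatography. Teuber oxidation of F3 with (KSO3)2NO under the conditions of step 1 then puts in the para oxygen and gives quinone 10.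

Step 5. Oxidation may stray to the allylic and benzylic positions or the alkene, the ring may be nitrated, or the radical cation may dimerise to diquinones before the hindered methoxy group is lost. The fallback sets out from 2 and comes back at 11, with no oxidative unmasking. Quinone 2 is reduced with Na2S2O4 to 3 and protected with MOMCl and i-Pr2NEt in CH2Cl2 as 1-bromo-2,5-bis(methoxymethoxy)-3-methylbenzene F4. n-BuLi at −78 °C gives [2,5-bis(methoxymethoxy)-3-methylphenyl]lithium F5, and CuBr·SMe2 converts it into [2,5-bis(methoxymethoxy)-3-methylphenyl]copper F6. Allylation with 6 as in step 4 gives 2,5-bis(methoxymethoxy)-1-methyl-3-[(2E,7R,11R)-phytyl]benzene F7. Acetal exchange with dilute HCl in MeOH at 0 °C to rt under argon, conditions in common use on ortho-prenylated aryl MOM ethers and stopped before any chroman forms, should free hydroquinone 11.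

**Further compounds**
F1 | step 7 | (2S,4′R,8′R)-δ-tocopherol, (2S)-2,8-dimethyl-2-[(4R,8R)-4,8,12-trimethyltridecyl]-3,4-dihydro-2H-chromen-6-ol | Cc1cc(O)cc2c1O[C@@](C)(CCC[C@H](C)CCC[C@H](C)CCCC(C)C)CC2
F2 | step 4 | sodium 2-methylphenoxide | Cc1ccccc1[O-].[Na+]
F3 | step 4 | 2-methyl-6-[(2E,7R,11R)-3,7,11,15-tetramethylhexadec-2-en-1-yl]phenol | Cc1cccc(C/C=C(\C)CCC[C@H](C)CCC[C@H](C)CCCC(C)C)c1O
F4 | step 5 | 1-bromo-2,5-bis(methoxymethoxy)-3-methylbenzene | COCOc1cc(C)c(OCOC)c(Br)c1
F5 | step 5 | [2,5-bis(methoxymethoxy)-3-methylphenyl]lithium | [Li]c1cc(OCOC)cc(C)c1OCOC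
F6 | step 5 | [2,5-bis(methoxymethoxy)-3-methylphenyl]copper | [Cu]c1cc(OCOC)cc(C)c1OCOC
F7 | step 5 | 2,5-bis(methoxymethoxy)-1-methyl-3-[(2E,7R,11R)-3,7,11,15-tetramethylhexadec-2-en-1-yl]benzene | COCOc1cc(C)c(OCOC)c(C/C=C(\C)CCC[C@H](C)CCC[C@H](C)CCCC(C)C)c1
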